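Retrosynthesis: the six O–CH3 bonds are cut first, then both bonds of the ArCH carbon of the seven-membered ring (to C2 of the fused resorcinol ring and to C4 of its 4-hydroxyphenyl group), which leaves an arylacetaldehyde and phenol.
Enabling feature: once the ArCH–resorcinol bond is cut, the central benzene ring carries the CH2 group at C1 and two trans-2,3-diaryl dihydrofurans fused at C2–C3 and C6–C5. These are (2R,3R) and (2S,3S), mirror images across the plane through C1 and C4, so the seco aldehyde is meso and its two 3,5-dioxyphenyl rings are enantiotopic.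
Further cuts: the C2–C3 bond of each dihydrofuran (carbene C–H insertion into a 4-methoxybenzyl ether) and the two aryl–carbonyl bonds (Friedel–Crafts). The side chain is carried as a 2-hydroxyethyl group masked as its 3,5-dimethoxybenzoate, because an arylacetic ester would close onto the neighbouring hydrazone to a benzodiazepinone.
Forward order: esterification of the side-chain alcohol, two successive aroylations of the central ring, exchange of two methyl ethers for 4-methoxybenzyl ethers, bis-hydrazone, both dihydrofuran rings at once, equilibration to trans/trans and isolation of the meso isomer, oxidation to the aldehyde, then the seven-membered ring and the ArCH carbon in one operation, and finally release of the six phenols.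
Stereochemistry: the four dihydrofuran centres are set only relative to each other (trans by thermodynamic control, meso by separation). The absolute configuration comes from a chiral Brønsted acid choosing one enantiotopic ring, and the ArCH centre from attack of phenol on the open face of the cyclic cation.

Key step: step 12

Assumption: 2-(3,5-dimethoxyphenyl)ethanol is taken as a catalogue compound, and for the acid of step 12 the enantiomer that selects the ring on the (S)-configured C3 is meant.

Step 1
Reactants: 1 2-(3,5-dimethoxyphenyl)ethanol; 2 3,5-dimethoxybenzoyl chloride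
Product: 3 2-(3,5-dimethoxyphenyl)ethyl 3,5-dimethoxybenzoate
Conditions: 2 (1.1 equiv), Et3N (1.5 equiv), DMAP (cat.), CH2Cl2, 0 °C → rt
Reagents that add atoms: none
Why: DMAP-catalysed O-acylation of the primary alcohol gives an ester that tolerates the Lewis acids of the next three steps and is cleaved later by hydrazine in the same pot as hydrazone formation.

Step 2
Reactants: 3 2-(3,5-dimethoxyphenyl)ethyl 3,5-dimethoxybenzoate; 2 3,5-dimethoxybenzoyl chloride
Product: 4 2-[2-(3,5-dimethoxybenzoyl)-3,5-dimethoxyphenyl]ethyl 3,5-dimethoxybenzoate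
Conditions: 2 (1.1 equiv), AlCl3 (2.5 equiv), CH2Cl2, −10 → 0 °C
Reagents that add atoms: none
Why: Friedel–Crafts acylation should go to C2 of the alkyl-substituted ring, ortho to one methoxy group and para to the other as in the acylation of orcinol dimethyl ether, while the benzoate ring is left alone because each of its activated positions is ortho or para to the AlCl3-bound ester carbonyl.

Step 3
Reactants: 4 2-[2-(3,5-dimethoxybenzoyl)-3,5-dimethoxyphenyl]ethyl 3,5-dimethoxybenzoate; 2 3,5-dimethoxybenzoyl chloride
Product: 5 2-[2,6-bis(3,5-dimethoxybenzoyl)-3,5-dimethoxyphenyl]ethyl 3,5-dimethoxybenzoate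
Conditions: 2 (1.5 equiv), AlCl3 (3 equiv), CH2Cl2, 0 °C → rt
Reagents that add atoms: none
Why: A second Friedel–Crafts acylation, run separately because the mono-ketone ring needs more acyl chloride and a higher temperature, should go to C6, which is meta to the first carbonyl, ortho to one methoxy group and para to the other, as in the 4,6-diacylation of resorcinol dimethyl ethers, rather than to C4 between the two methoxy groups.

Step 4
Reactants: 5 2-[2,6-bis(3,5-dimethoxybenzoyl)-3,5-dimethoxyphenyl]ethyl 3,5-dimethoxybenzoate
Product: 6 2-[2,6-bis(3,5-dimethoxybenzoyl)-3,5-dihydroxyphenyl]ethyl 3,5-dimethoxybenzoate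
Conditions: BCl3 (3 equiv), CH2Cl2, −78 → 0 °C
Reagents that add atoms: none
Why: Chelation-controlled demethylation, in which BCl3 binds each ketone oxygen and cleaves only the methyl ether ortho to it, so the six methoxy groups meta to a carbonyl and the ester are kept.

Step 5
Reactants: 6 2-[2,6-bis(3,5-dimethoxybenzoyl)-3,5-dihydroxyphenyl]ethyl 3,5-dimethoxybenzoate; 7 4-methoxybenzyl chloride
Product: 8 2-[2,6-bis(3,5-dimethoxybenzoyl)-3,5-bis(4-methoxybenzyloxy)phenyl]ethyl 3,5-dimethoxybenzoate
Conditions: 7 (2.5 equiv), K2CO3, nBu4NI (cat.), DMF, 60 °C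
Reagents that add atoms: none
Why: Williamson etherification of the two ketone-bonded phenols places next to each carbonyl the OCH2Ar group whose C–H bond will later be inserted into, and ester and ketones are inert to carbonate in DMF.

Step 6
Reactants: 8 2-[2,6-bis(3,5-dimethoxybenzoyl)-3,5-bis(4-methoxybenzyloxy)phenyl]ethyl 3,5-dimethoxybenzoate
Product: 9 2-{2,6-bis[(3,5-dimethoxyphenyl)(hydrazinylidene)methyl]-3,5-bis(4-methoxybenzyloxy)phenyl}ethanol (hydrazone geometry not defined)
Conditions: N2H4·H2O (20 equiv), AcOH (cat.), n-BuOH, 110 °C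
Reagents that add atoms: hydrazine, NN
Why: Hydrazone condensation at both hindered diaryl ketones under forcing conditions, with hydrazinolysis of the remote benzoate in the same pot, which frees the primary alcohol and, unlike an arylacetic ester, cannot lactamise with a hydrazone.

Step 7
Reactants: 9 2-{2,6-bis[(3,5-dimethoxyphenyl)(hydrazinylidene)methyl]-3,5-bis(4-methoxybenzyloxy)phenyl}ethanol
Product: 10 triisopropylsilyl ether of 9
Conditions: iPr3SiCl, imidazole, DMF, 0 °C → rt
Reagents that add atoms: chlorotriisopropylsilane, CC(C)[Si](Cl)(C(C)C)C(C)C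
Why: Selective O-silylation of the primary alcohol (the hydrazone NH2 groups are poor nucleophiles toward the bulky silyl chloride) removes the O–H bond into which a carbene would otherwise insert.

Step 8
Reactants: 10 triisopropylsilyl ether of 9
Product: 12 3,5-bis(3,5-dimethoxyphenyl)-2,6-bis(4-methoxyphenyl)-4-[2-(triisopropylsilyloxy)ethyl]-2,3,5,6-tetrahydrobenzo[1,2-b:5,4-b']difuran as a mixture of diastereomers, via bis(diazo) compound 11 (not isolated)
Conditions: MnO2, CH2Cl2, rt, filter; then Rh2(OAc)4 (2 mol%), CH2Cl2, 0 °C → rt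
Reagents that add atoms: none
Why: MnO2 dehydrogenates each hydrazone to a diaryldiazomethane, and dirhodium tetraacetate turns it into a donor/donor carbene that undergoes intramolecular 1,5 C–H insertion into the neighbouring ArO–CH2–Ar bond, forming C2–C3 of a 2,3-diaryl dihydrobenzofuran; the two insertions are independent, so both relative arrangements of the two C3 centres should form and the cis/trans question is left to step 9.

Step 9
Reactants: 12 bis(dihydrobenzofuran) silyl ether, diastereomer mixture
Product: 13 meso-(2R,3R,5S,6S)-3,5-bis(3,5-dimethoxyphenyl)-2,6-bis(4-methoxyphenyl)-4-[2-(triisopropylsilyloxy)ethyl]-2,3,5,6-tetrahydrobenzo[1,2-b:5,4-b']difuran (both rings 2,3-trans, both dimethoxyphenyl groups on the same face)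
Conditions: CF3CO2H (10 equiv), CH2Cl2, 0 °C → rt; chromatography on silica
Reagents that add atoms: none
Why: Acid-mediated epimerisation, in which each benzylic C2–O bond ionises reversibly to a 4-methoxybenzyl cation and recloses to the more stable 2,3-trans ring, leaves only the meso (syn) and the racemic C2-symmetric (anti) isomers, which are diastereomers separable on silica, the meso one being the isomer that would show a single peak on a chiral stationary phase.

Step 10
Reactants: 13 meso silyl ether
Product: 14 2-[(2R,3R,5S,6S)-3,5-bis(3,5-dimethoxyphenyl)-2,6-bis(4-methoxyphenyl)-2,3,5,6-tetrahydrobenzo[1,2-b:5,4-b']difuran-4-yl]ethanol (meso)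
Conditions: nBu4NF, THF, 0 °C → rt
Reagents that add atoms: none
Why: Fluoride-induced desilylation of the primary silyl ether, to which no other group in the molecule responds.

Step 11
Reactants: 14 meso alcohol
Product: 15 2-[(2R,3R,5S,6S)-3,5-bis(3,5-dimethoxyphenyl)-2,6-bis(4-methoxyphenyl)-2,3,5,6-tetrahydrobenzo[1,2-b:5,4-b']difuran-4-yl]acetaldehyde (meso)
Conditions: Dess–Martin periodinane, CH2Cl2, 0 °C → rt
Reagents that add atoms: none
Why: Dess–Martin oxidation gives the arylacetaldehyde without strong acid, which could start the cyclisation in racemic form, and the aldehyde is used at once.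

Step 12
Reactants: 15 meso aldehyde; 16 phenol
Product: 18 hexamethyl ether of the target bearing a free 4-hydroxyphenyl group on the S-configured ArCH carbon of the seven-membered ring, via cyclic benzylic alcohol 17 (not isolated)
Conditions: 3,3'-bis(2,4,6-triisopropylphenyl)-1,1'-binaphthyl-2,2'-diyl N-(trifluoromethanesulfonyl)phosphoramide (10 mol%, enantiomer chosen for the configuration of 18), 16 (10 equiv), 5 Å MS, toluene, −40 → 0 °C
Reagents that add atoms: none
Why: Proposed new method: the N-triflyl phosphoramide activates the aldehyde, C2 of one 3,5-dimethoxyphenyl ring (ortho to one methoxy, para to the other) attacks the carbonyl carbon in a 7-exo-trig Friedel–Crafts hydroxyalkylation that closes the seven-membered ring, the benzylic alcohol 17 is ionised by the same acid to a 2,4-dimethoxybenzylic cation, and phenol adds through its para carbon and rearomatises. The closest known reactions are the acid-mediated double arylation of aldehydes to 1,1-diarylalkanes and chiral phosphoric acid-catalysed desymmetrising Friedel–Crafts and Pictet–Spengler-type cyclisations. Because 15 is meso, its two pendant rings are enantiotopic and the chiral ion pair in the first C–C bond formation decides which one closes; closure onto the ring on the (S)-configured C3 turns the four existing centres into those of the target enantiomer (2S,3S in the dihydrofuran fused to the seven-membered ring and 2R,3R in the other). The new ArCH centre is set by the substrate: the inner face of the cyclic cation is covered by the unreacted dimethoxyphenyl ring and its dihydrofuran, so phenol should enter from the outer face and give the S configuration. The step needs selection between the two rings (catalyst), para over ortho attack of phenol (bulk of the cation, hydrogen bonding of the phenol OH to the phosphoramide) and intermolecular over transannular capture of the cation, which the excess of phenol and the strain of the doubly bridged alternative should secure. Low temperature and molecular sieves are meant to limit re-ionisation of the product, which would erode the enantiomeric purity.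

Step 13
Reactants: 18 hexamethyl ether
Product: 19 CNP0136963.1
Conditions: BBr3 (15 equiv), CH2Cl2, −78 → 0 °C
Reagents that add atoms: none
Why: Lewis acid-mediated cleavage of all six aryl methyl ethers; the trans dihydrofurans are already the thermodynamic isomers, and working cold with an early quench should keep the diarylmethine centre intact.

Compound list
1 | 2-(3,5-dimethoxyphenyl)ethanol | COc1cc(CCO)cc(OC)c1 | starting material
2 | 3,5-dimethoxybenzoyl chloride | COc1cc(OC)cc(C(=O)Cl)c1 | starting material
3 | 2-(3,5-dimethoxyphenyl)ethyl 3,5-dimethoxybenzoate | COc1cc(CCOC(=O)c2cc(OC)cc(OC)c2)cc(OC)c1 | intermediate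
4 | 2-[2-(3,5-dimethoxybenzoyl)-3,5-dimethoxyphenyl]ethyl 3,5-dimethoxybenzoate | COc1cc(OC)c(C(=O)c2cc(OC)cc(OC)c2)c(CCOC(=O)c2cc(OC)cc(OC)c2)c1 | intermediate
5 | 2-[2,6-bis(3,5-dimethoxybenzoyl)-3,5-dimethoxyphenyl]ethyl 3,5-dimethoxybenzoate | COc1cc(OC)c(C(=O)c2cc(OC)cc(OC)c2)c(CCOC(=O)c2cc(OC)cc(OC)c2)c1C(=O)c1cc(OC)cc(OC)c1 | intermediate
6 | 2-[2,6-bis(3,5-dimethoxybenzoyl)-3,5-dihydroxyphenyl]ethyl 3,5-dimethoxybenzoate | Oc1cc(O)c(C(=O)c2cc(OC)cc(OC)c2)c(CCOC(=O)c2cc(OC)cc(OC)c2)c1C(=O)c1cc(OC)cc(OC)c1 | intermediate
7 | 4-methoxybenzyl chloride | COc1ccc(CCl)cc1 | starting material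
8 | 2-[2,6-bis(3,5-dimethoxybenzoyl)-3,5-bis(4-methoxybenzyloxy)phenyl]ethyl 3,5-dimethoxybenzoate | COc1ccc(COc2cc(OCc3ccc(OC)cc3)c(C(=O)c3cc(OC)cc(OC)c3)c(CCOC(=O)c3cc(OC)cc(OC)c3)c2C(=O)c2cc(OC)cc(OC)c2)cc1 | intermediate
9 | 2-{2,6-bis[(3,5-dimethoxyphenyl)(hydrazinylidene)methyl]-3,5-bis(4-methoxybenzyloxy)phenyl}ethanol | COc1ccc(COc2cc(OCc3ccc(OC)cc3)c(C(=NN)c3cc(OC)cc(OC)c3)c(CCO)c2C(=NN)c2cc(OC)cc(OC)c2)cc1 | intermediate
10 | triisopropylsilyl ether of 9 | COc1ccc(COc2cc(OCc3ccc(OC)cc3)c(C(=NN)c3cc(OC)cc(OC)c3)c(CCO[Si](C(C)C)(C(C)C)C(C)C)c2C(=NN)c2cc(OC)cc(OC)c2)cc1 | intermediate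
11 | bis(diazo) compound from 10 | COc1ccc(COc2cc(OCc3ccc(OC)cc3)c(C(=[N+]=[N-])c3cc(OC)cc(OC)c3)c(CCO[Si](C(C)C)(C(C)C)C(C)C)c2C(=[N+]=[N-])c2cc(OC)cc(OC)c2)cc1 | intermediate (not isolated)
12 | 3,5-bis(3,5-dimethoxyphenyl)-2,6-bis(4-methoxyphenyl)-4-[2-(triisopropylsilyloxy)ethyl]-2,3,5,6-tetrahydrobenzo[1,2-b:5,4-b']difuran, mixture of diastereomers (configuration not defined) | CC(C)[Si](OCCc1c2c(cc3c1C(c1cc(OC)cc(OC)c1)C(c1ccc(OC)cc1)O3)OC(c1ccc(OC)cc1)C2c1cc(OC)cc(OC)c1)(C(C)C)C(C)C | intermediate
13 | meso-(2R,3R,5S,6S) isomer of 12, both rings trans | CC(C)[Si](OCCc1c2c(cc3c1[C@@H](c1cc(OC)cc(OC)c1)[C@H](c1ccc(OC)cc1)O3)O[C@H](c1ccc(OC)cc1)[C@H]2c1cc(OC)cc(OC)c1)(C(C)C)C(C)C | intermediate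
14 | meso 2-[(2R,3R,5S,6S)-3,5-bis(3,5-dimethoxyphenyl)-2,6-bis(4-methoxyphenyl)-2,3,5,6-tetrahydrobenzo[1,2-b:5,4-b']difuran-4-yl]ethanol | OCCc1c2c(cc3c1[C@@H](c1cc(OC)cc(OC)c1)[C@H](c1ccc(OC)cc1)O3)O[C@H](c1ccc(OC)cc1)[C@H]2c1cc(OC)cc(OC)c1 | intermediate
15 | meso 2-[(2R,3R,5S,6S)-3,5-bis(3,5-dimethoxyphenyl)-2,6-bis(4-methoxyphenyl)-2,3,5,6-tetrahydrobenzo[1,2-b:5,4-b']difuran-4-yl]acetaldehyde | O=CCc1c2c(cc3c1[C@@H](c1cc(OC)cc(OC)c1)[C@H](c1ccc(OC)cc1)O3)O[C@H](c1ccc(OC)cc1)[C@H]2c1cc(OC)cc(OC)c1 | intermediate
16 | phenol | Oc1ccccc1 | starting material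
17 | cyclic benzylic alcohol: seven-membered ring closed onto the dimethoxyphenyl ring of the (2S,3S)-dihydrofuran, OH on the former aldehyde carbon (carbinol configuration not defined) | OC1Cc2c3c(cc4c2[C@@H](c2cc(OC)cc(OC)c2)[C@H](c2ccc(OC)cc2)O4)O[C@H](c2ccc(OC)cc2)[C@H]3c2cc(OC)cc(OC)c21 | intermediate (not isolated)
18 | hexamethyl ether of the target, free 4-hydroxyphenyl on the (S)-configured ArCH carbon of the seven-membered ring | Oc1ccc([C@@H]2Cc3c4c(cc5c3[C@@H](c3cc(OC)cc(OC)c3)[C@H](c3ccc(OC)cc3)O5)O[C@H](c3ccc(OC)cc3)[C@H]4c3cc(OC)cc(OC)c32)cc1 | intermediate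
19 | CNP0136963.1 | Oc1ccc([C@@H]2Cc3c4c(cc5c3[C@@H](c3cc(O)cc(O)c3)[C@H](c3ccc(O)cc3)O5)O[C@H](c3ccc(O)cc3)[C@H]4c3cc(O)cc(O)c32)cc1 | target

Total step count: 13. Longest linear sequence: 13 steps (from 1).

Steps most likely to fail

Step 12. The acid may discriminate poorly between the two enantiotopic rings. The cation may also lose a proton to the cycloheptene or be captured by the second ring, and the product may re-ionise and lose enantiomeric purity. The fallback sets out from 15 and forms the two aryl bonds one after the other by known reactions. 4-Methoxyphenylmagnesium bromide (THF, −78 °C) should add to the aldehyde to give the racemic carbinol F1. CF3CO2H in CH2Cl2 at low temperature should ionise it to the 4-methoxybenzylic cation, which either pendant ring captures in an intramolecular Friedel–Crafts alkylation; the aryl group is expected on the outer face. This gives the heptamethyl ether F2 as a racemate, from which the enantiomer shown would be obtained by preparative chromatography on a chiral stationary phase. BBr3 would then cleave its seven methyl ethers, and the sequence comes back to the route at 19.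

Step 8. The carbenes may insert into the C–H bonds next to the silyl ether or couple with each other instead of inserting into the OCH2Ar groups. The unselective pairing of the two C3 centres also costs the anti half of the material. The fallback sets out from 8 and avoids carbenes. Irradiation (350 nm, benzene) should bring about a double Norrish–Yang cyclisation (δ-hydrogen abstraction from each OCH2Ar group by the excited ketone, then radical recombination) to the bis(3-hydroxy-dihydrobenzofuran) F3. Et3SiH with CF3CO2H in CH2Cl2 should remove both tertiary benzylic hydroxyl groups by ionic hydrogenation and equilibrate C2 to trans, giving after separation of the syn isomer the meso ester F4. K2CO3 in MeOH would cleave the benzoate, and the sequence comes back to the route at 14.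

Step 6. Condensation at the doubly ortho-substituted ketones may stall, and prolonged heating with hydrazine may degrade the material. The fallback sets out from 6, whose carbonyl groups are activated by hydrogen bonds from the free ortho phenols and carry a smaller neighbour. N2H4·H2O in EtOH at 80 °C should give the bis-hydrazone triol F5, the ester being cleaved as before. Selective O-alkylation of the two phenols with 7 (K2CO3, acetone) then comes back to the route at 9.

Further compounds
F1 | step 12 | 1-(4-methoxyphenyl)-2-[(2R,3R,5S,6S)-3,5-bis(3,5-dimethoxyphenyl)-2,6-bis(4-methoxyphenyl)-2,3,5,6-tetrahydrobenzo[1,2-b:5,4-b']difuran-4-yl]ethanol, racemic at the carbinol carbon | COc1ccc(C(O)Cc2c3c(cc4c2[C@@H](c2cc(OC)cc(OC)c2)[C@H](c2ccc(OC)cc2)O4)O[C@H](c2ccc(OC)cc2)[C@H]3c2cc(OC)cc(OC)c2)cc1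
F2 | step 12 | heptamethyl ether of the target (4-methoxyphenyl in place of the 4-hydroxyphenyl of 18), enantiomer shown after resolution of the racemate | COc1ccc([C@@H]2Cc3c4c(cc5c3[C@@H](c3cc(OC)cc(OC)c3)[C@H](c3ccc(OC)cc3)O5)O[C@H](c3ccc(OC)cc3)[C@H]4c3cc(OC)cc(OC)c32)cc1
F3 | step 8 | 2-[3,5-bis(3,5-dimethoxyphenyl)-3,5-dihydroxy-2,6-bis(4-methoxyphenyl)-2,3,5,6-tetrahydrobenzo[1,2-b:5,4-b']difuran-4-yl]ethyl 3,5-dimethoxybenzoate, mixture of diastereomers | COc1cc(OC)cc(C(=O)OCCc2c3c(cc4c2C(O)(c2cc(OC)cc(OC)c2)C(c2ccc(OC)cc2)O4)OC(c2ccc(OC)cc2)C3(O)c2cc(OC)cc(OC)c2)c1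
F4 | step 8 | 3,5-dimethoxybenzoate of 14 (meso, both rings trans) | COc1cc(OC)cc(C(=O)OCCc2c3c(cc4c2[C@@H](c2cc(OC)cc(OC)c2)[C@H](c2ccc(OC)cc2)O4)O[C@H](c2ccc(OC)cc2)[C@H]3c2cc(OC)cc(OC)c2)c1
F5 | step 6 | 2-{2,6-bis[(3,5-dimethoxyphenyl)(hydrazinylidene)methyl]-3,5-dihydroxyphenyl}ethanol | NN=C(c1cc(OC)cc(OC)c1)c1c(O)cc(O)c(C(=NN)c2cc(OC)cc(OC)c2)c1CCO
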